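**Retrosynthetic overview**

1. The target comes from its pentamethyl ether bis(triflate) pivalate 15 by deprotection. The second dihydrofuran is opened at O–C7c (Mitsunobu) and at C8c–C14b (Friedel–Crafts opening of (R,R)-oxirane 4 by phenol 13).
2. The ampelopsin-B-type core 13 comes from triol 12 by Mitsunobu closure of the first dihydrofuran (O–C7a).
3. Key disconnection: both C–C bonds that tie unit a to unit b, C8a–C10b and C10a–C7b, are made together in a formal (4+3) annulation of stilbene 9 with (S,S)-oxirane 3.
4. Enabling feature: the seven-membered ring (C10b, C8a, C9a, C10a, C7b, C8b, C9b) sits between two resorcinol-type rings, the central ring D of unit b and ring B of unit a. Their carbons C10b and C10a are ortho/para to oxygen and nucleophilic, while C8a and C7b are benzylic and can be made electrophilic (C8a as an oxirane carbon, C7b as the cation of the C7b=C8b stilbene, stabilised by the 4-methoxyphenyl-type ring C).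
5. Ring order: seven-membered carbocycle (step 7), first dihydrofuran (step 9), second dihydrofuran (step 11). Both oxiranes come from one stilbene 2 with enantiomeric Shi ketones.

Key step: step 7

Remark on the chemistry: the SMILES is read as the (7aS,8aS,7bS,7cR,8cR) isomer with both dihydrobenzofurans trans; stilbenoid locants with the suffixes a, b and c for the three resveratrol-type units are used throughout, where unit a is C7a (bears O and ring A, the 4-oxygenated phenyl ring) and C8a (bears ring B, the 3,5-dioxygenated ring C9a–C14a), unit b is C7b (CH bearing ring C, the 2,4-dioxygenated phenyl ring), C8b (CH2) and the central ring D (C9b–C14b), and unit c is C7c (bears O and ring E, the 4-oxygenated phenyl ring) and C8c (bears ring G, the 3,5-dioxygenated phenyl ring).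

**Route**

Step 1
Reactants: 1 pterostilbene
Product: 2 (E)-4-(3,5-dimethoxystyryl)phenyl trifluoromethanesulfonate
Conditions: Tf2O, pyridine, CH2Cl2, 0 °C
Reagents that add atoms: trifluoromethanesulfonic anhydride, O=S(=O)(OS(=O)(=O)C(F)(F)F)C(F)(F)F
Why: Sulfonylation of the phenol (aryl triflate formation); the triflate later switches off the benzylic carbon next to ring A (or ring E) in the oxirane openings and keeps the benzylic C–O bonds of the dihydrofurans inert to acid.

Step 2
Reactants: 2 stilbene triflate
Product: 3 4-[(2S,3S)-3-(3,5-dimethoxyphenyl)oxiran-2-yl]phenyl trifluoromethanesulfonate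
Conditions: ent-Shi ketone (1,2:4,5-di-O-isopropylidene-β-L-erythro-2,3-hexodiulo-2,6-pyranose, 30 mol %), KHSO5 (as 2KHSO5·KHSO4·K2SO4), K2CO3, Bu4NHSO4 (cat.), MeCN/CH2(OMe)2/aq. Na2B4O7 buffer, 0 °C
Reagents that add atoms: potassium peroxymonosulfate, [K+].[O-]S(=O)(=O)OO
Why: Shi asymmetric epoxidation of a trans-stilbene; the chiral dioxirane should set both oxirane carbons (S,S) under catalyst control through the spiro transition state.

Step 3
Reactants: 2 stilbene triflate
Product: 4 4-[(2R,3R)-3-(3,5-dimethoxyphenyl)oxiran-2-yl]phenyl trifluoromethanesulfonate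
Conditions: Shi ketone (1,2:4,5-di-O-isopropylidene-β-D-erythro-2,3-hexodiulo-2,6-pyranose, 30 mol %), KHSO5 (as 2KHSO5·KHSO4·K2SO4), K2CO3, Bu4NHSO4 (cat.), MeCN/CH2(OMe)2/aq. Na2B4O7 buffer, 0 °C
Reagents that add atoms: potassium peroxymonosulfate, [K+].[O-]S(=O)(=O)OO
Why: Shi asymmetric epoxidation with the D-fructose-derived ketone, which should give the (R,R)-oxirane, the source of both stereocenters of unit c.

Step 4
Reactants: 5 2-bromo-5-methoxyphenol
Product: 6 2-bromo-5-methoxyphenyl pivalate
Conditions: t-BuCOCl, Et3N, DMAP (cat.), CH2Cl2, 0 °C to 20 °C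
Reagents that add atoms: pivaloyl chloride, CC(C)(C)C(=O)Cl
Why: O-Acylation of the phenol; the pivalate makes the future ring C a poor Friedel–Crafts nucleophile while its para-methoxy group is kept for stabilising the C7b cation.

Step 5
Reactants: 7 3,5-bis(benzyloxy)benzaldehyde
Product: 8 3,5-bis(benzyloxy)styrene
Conditions: Ph3PCH3Br, KOtBu, THF, 0 °C to 20 °C
Reagents that add atoms: methyltriphenylphosphonium bromide, C[P+](c1ccccc1)(c1ccccc1)c1ccccc1.[Br-]
Why: Wittig methylenation of an aromatic aldehyde.

Step 6
Reactants: 8 3,5-bis(benzyloxy)styrene; 6 2-bromo-5-methoxyphenyl pivalate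
Product: 9 (E)-2-[3,5-bis(benzyloxy)styryl]-5-methoxyphenyl pivalate (stilbene of unit b)
Conditions: Pd(OAc)2 (5 mol %), P(o-tol)3 (10 mol %), Et3N, DMF, 100 °C
Reagents that add atoms: none
Why: Mizoroki–Heck coupling of an aryl bromide with a styrene; β-arylation and syn β-hydride elimination should give the E-stilbene.

Step 7
Reactants: 9 stilbene of unit b; 3 (S,S)-oxirane
Product: 11 seven-membered-ring carbinol (C7a R; C8a S; C7b S; ring D as its bis(benzyl ether)), via open-chain arylation adduct 10 (not isolated)
Conditions: TfOH (5 mol %), (CF3)2CHOH/CH2Cl2 (4:1), −20 °C to 20 °C, 3 added slowly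
Reagents that add atoms: none
Why: Proposed new method: a domino Friedel–Crafts oxirane arylation/alkene hydroarylation (formal (4+3) annulation of an aryl oxirane with a 2-vinyl resorcinol ether) is put forward, whose closest known reaction types are the stereospecific, invertive arylation of aryl oxiranes by electron-rich arenes in fluoroalcohols and the acid-induced closure of ε-viniferin-type stilbenes to the ampelopsin B ring system. Mechanistically, acid-activated 3 should be opened in an SN2-like way at its 3,5-dimethoxybenzylic carbon by C10b of 9 (inversion, giving 10), after which protonation of the stilbene at C8b (or direct collapse of the first arenium ion, whose charge is delocalised onto C7b) gives the 4-methoxyphenyl-stabilised C7b cation that is trapped by C10a of the newly attached ring B. The only ring closed is the seven-membered carbocycle, formed by a 7-endo-trig cation–arene (Friedel–Crafts) closure. C8a is fixed by inversion of the (S)-oxirane carbon and C7a is carried through unchanged, while C7b is set by substrate control: attack on the face that places ring C trans (1,4 across the new ring) to the bulky C8a side chain lets one large group stay pseudo-axial and the other pseudo-equatorial in the boat-like transition state, the relative configuration of the ampelopsin B series. The step needs four selectivities, each built into the substrates: the oxirane carbon (the 4-triflyloxyphenyl group switches off C7a), the arene site (C10b and C14b are equivalent and C12b lies between two benzyloxy groups), ring D over ring C and over the alkene carbon (pivalate deactivation of ring C), and C7b rather than C8b as the cationic carbon (para-methoxy group of ring C).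

Step 8
Reactants: 11 seven-membered-ring carbinol
Product: 12 triol (two free phenols at C11b and C13b; secondary carbinol at C7a)
Conditions: BCl3, C6HMe5, CH2Cl2, −78 °C; then MeOH, H2O
Reagents that add atoms: none
Why: Lewis-acid debenzylation of aryl benzyl ethers with pentamethylbenzene as cation scavenger; at −78 °C the methyl ethers, the triflate, the pivalate and the deactivated benzylic alcohol should be left alone.

Step 9
Reactants: 12 triol
Product: 13 ampelopsin-B-type core phenol (7aS,8aS,7bS), free OH at C13b
Conditions: PPh3, DIAD, THF, 0 °C to 20 °C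
Reagents that add atoms: none
Why: Intramolecular Mitsunobu etherification (5-exo-tet); only the C11b phenol can reach C7a, and inversion of the (R)-carbinol gives the trans-dihydrobenzofuran with C7a (S).

Step 10
Reactants: 13 core phenol; 4 (R,R)-oxirane
Product: 14 C14b-alkylated phenol carrying the chain CH(3,5-dimethoxyphenyl)–CH(OH)(4-triflyloxyphenyl) (C8c R; C7c S)
Conditions: TfOH (5 mol %), (CF3)2CHOH/CH2Cl2 (4:1), −20 °C to 0 °C
Reagents that add atoms: none
Why: Friedel–Crafts arylation of an aryl oxirane in fluoroalcohol; ring D is now the only phenol ring and C14b is its only carbon ortho to the hydroxyl and para to the planar dihydrofuran oxygen, the oxirane again opens at the 3,5-dimethoxybenzylic carbon, and inversion sets C8c (R).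

Step 11
Reactants: 14 C14b-alkylated phenol
Product: 15 fully protected trimer (7aS,8aS,7bS,7cR,8cR)
Conditions: PPh3, DIAD, THF, 0 °C to 20 °C
Reagents that add atoms: none
Why: Second intramolecular Mitsunobu etherification (5-exo-tet) between the C13b phenol and the C7c carbinol; inversion of the (S)-carbinol gives the trans-dihydrobenzofuran with C7c (R).

Step 12
Reactants: 15 fully protected trimer
Product: 16 pentamethyl ether triphenol (free OH on rings A and E and at position 2 of ring C)
Conditions: Et4NOH (aq.), 1,4-dioxane, 20 °C to 40 °C, Ar; then dilute HCl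
Reagents that add atoms: none
Why: Hydroxide cleavage of the two aryl triflates (attack at sulfur) and saponification of the aryl pivalate; the methyl ethers and all five stereocenters are not touched by base.

Step 13
Reactants: 16 pentamethyl ether triphenol
Product: 17 CNP0154047.3 (target)
Conditions: BBr3 (excess), CH2Cl2, −78 °C to 0 °C; then H2O
Reagents that add atoms: none
Why: Lewis-acid demethylation of aryl methyl ethers with BBr3, the usual last step for permethylated resveratrol oligomers; the free 4-hydroxyphenyl groups are tied up as aryloxyboranes, which should damp ionisation of the benzylic C–O bonds.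

**Compound list**

1 | pterostilbene, (E)-4-(3,5-dimethoxystyryl)phenol | COc1cc(/C=C/c2ccc(O)cc2)cc(OC)c1 | starting material
2 | (E)-4-(3,5-dimethoxystyryl)phenyl trifluoromethanesulfonate | COc1cc(/C=C/c2ccc(OS(=O)(=O)C(F)(F)F)cc2)cc(OC)c1 | intermediate
3 | 4-[(2S,3S)-3-(3,5-dimethoxyphenyl)oxiran-2-yl]phenyl trifluoromethanesulfonate (trans) | COc1cc(cc(OC)c1)[C@@H]1O[C@H]1c1ccc(OS(=O)(=O)C(F)(F)F)cc1 | intermediate
4 | 4-[(2R,3R)-3-(3,5-dimethoxyphenyl)oxiran-2-yl]phenyl trifluoromethanesulfonate (trans) | COc1cc(cc(OC)c1)[C@H]1O[C@@H]1c1ccc(OS(=O)(=O)C(F)(F)F)cc1 | intermediate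
5 | 2-bromo-5-methoxyphenol | COc1ccc(Br)c(O)c1 | starting material
6 | 2-bromo-5-methoxyphenyl pivalate | COc1ccc(Br)c(OC(=O)C(C)(C)C)c1 | intermediate
7 | 3,5-bis(benzyloxy)benzaldehyde | O=Cc1cc(OCc2ccccc2)cc(OCc2ccccc2)c1 | starting material
8 | 3,5-bis(benzyloxy)styrene | C=Cc1cc(OCc2ccccc2)cc(OCc2ccccc2)c1 | intermediate
9 | (E)-2-[3,5-bis(benzyloxy)styryl]-5-methoxyphenyl pivalate | COc1ccc(/C=C/c2cc(OCc3ccccc3)cc(OCc3ccccc3)c2)c(OC(=O)C(C)(C)C)c1 | intermediate
10 | (1R,2S)-2-{2,4-bis(benzyloxy)-6-[(E)-4-methoxy-2-(pivaloyloxy)styryl]phenyl}-2-(3,5-dimethoxyphenyl)-1-[4-(triflyloxy)phenyl]ethanol | FC(F)(F)S(=O)(=O)Oc1ccc(cc1)[C@H](O)[C@@H](c1cc(OC)cc(OC)c1)c1c(OCc2ccccc2)cc(OCc2ccccc2)cc1/C=C/c1ccc(OC)cc1OC(=O)C(C)(C)C | intermediate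
11 | dibenzo-fused cycloheptane (rings D and B) carrying the (R)-CH(OH)(4-triflyloxyphenyl) group on C8a (S), ring C (4-methoxy-2-pivaloyloxyphenyl) on C7b (S), benzyloxy groups at C11b and C13b, methoxy groups at C11a and C13a | FC(F)(F)S(=O)(=O)Oc1ccc(cc1)[C@H](O)[C@@H]1c2c(OCc3ccccc3)cc(OCc3ccccc3)cc2C[C@@H](c2ccc(OC)cc2OC(=O)C(C)(C)C)c2c(OC)cc(OC)cc21 | intermediate
12 | as 11, free phenols at C11b and C13b in place of the benzyl ethers | FC(F)(F)S(=O)(=O)Oc1ccc(cc1)[C@H](O)[C@@H]1c2c(O)cc(O)cc2C[C@@H](c2ccc(OC)cc2OC(=O)C(C)(C)C)c2c(OC)cc(OC)cc21 | intermediate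
13 | (7aS,8aS,7bS) core: trans-dihydrobenzofuran fused to the seven-membered ring, OH at C13b, ring A as 4-triflate, ring B dimethoxy, ring C 4-methoxy-2-pivaloyloxy | FC(F)(F)S(=O)(=O)Oc1ccc([C@H]2Oc3cc(O)cc4c3[C@@H]2c2cc(OC)cc(OC)c2[C@H](c2ccc(OC)cc2OC(=O)C(C)(C)C)C4)cc1 | intermediate
14 | 13 carrying at C14b the chain (R)-CH(3,5-dimethoxyphenyl)–(S)-CH(OH)(4-triflyloxyphenyl) | FC(F)(F)S(=O)(=O)Oc1ccc([C@H]2Oc3cc(O)c(c5c3[C@@H]2c2cc(OC)cc(OC)c2[C@H](c2ccc(OC)cc2OC(=O)C(C)(C)C)C5)[C@@H](c2cc(OC)cc(OC)c2)[C@H](O)c2ccc(OS(=O)(=O)C(F)(F)F)cc2)cc1 | intermediate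
15 | (7aS,8aS,7bS,7cR,8cR) protected trimer: target skeleton, triflates on rings A and E, pivalate at position 2 of ring C, five methyl ethers | FC(F)(F)S(=O)(=O)Oc1ccc([C@H]2Oc3cc4c(c5c3[C@@H]2c2cc(OC)cc(OC)c2[C@H](c2ccc(OC)cc2OC(=O)C(C)(C)C)C5)[C@@H](c2cc(OC)cc(OC)c2)[C@H](c2ccc(OS(=O)(=O)C(F)(F)F)cc2)O4)cc1 | intermediate
16 | (7aS,8aS,7bS,7cR,8cR) pentamethyl ether of the target (methyl ethers on rings B and G and at position 4 of ring C) | Oc1ccc([C@H]2Oc3cc4c(c5c3[C@@H]2c2cc(OC)cc(OC)c2[C@H](c2ccc(OC)cc2O)C5)[C@@H](c2cc(OC)cc(OC)c2)[C@H](c2ccc(O)cc2)O4)cc1 | intermediate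
17 | CNP0154047.3, (7aS,8aS,7bS,7cR,8cR) | Oc1ccc([C@H]2Oc3cc4c(c5c3[C@@H]2c2cc(O)cc(O)c2[C@H](c2ccc(O)cc2O)C5)[C@@H](c2cc(O)cc(O)c2)[C@H](c2ccc(O)cc2)O4)cc1 | target

**Step count**

Total steps: 13. Longest linear sequence: 9 steps (steps 5 to 13 from 7, or steps 1, 2 and 7 to 13 from 1).

**Steps most likely to fail**

Step 7 (bears the label "Proposed new method:"). The cationic events may be mistimed: the stilbene may be protonated and oligomerise before the oxirane is consumed, the oxirane may undergo Meinwald rearrangement, or the seven-membered ring may close with poor facial selectivity while the side chain is still open. The fallback separates the events and uses known chemistry only. It sets out from 9 and 3: the oxirane is arylated alone (Sc(OTf)3 cat., (CF3)2CHOH, 0 °C, no strong Brønsted acid) and adduct 10 is isolated. BCl3/C6HMe5 at −78 °C gives the stilbene triol F1. Mitsunobu closure gives the ε-viniferin-type trans-dihydrobenzofuran stilbene F2. TfOH in (CF3)2CHOH (or H2SO4 in MeOH) then closes the seven-membered ring on the closed dihydrofuran, the substrate class for which this cyclisation is known, and the sequence returns to the route at 13.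

Step 10. The phenol oxygen may be alkylated instead of carbon, or the oxirane may be attacked by C12b or by ring B. The fallback moves the second arylation to the ether stage, where no free phenol exists and C12b lies between two benzyloxy groups. It sets out from 11: arylation of 4 under the conditions of step 7 gives the bis(benzyl ether) diol F3. BCl3/C6HMe5 gives the tetraol F4. A double Mitsunobu reaction closes both dihydrofurans at once and returns to the route at 15.

Step 13. The Lewis acid may open the benzylic C–O bonds of the dihydrofurans or reverse the Friedel–Crafts bond at C7b during the fivefold demethylation. The fallback changes from electrophilic to nucleophilic dealkylation. It sets out from 16: NaSEt in DMF at 130 °C under argon cleaves the methyl ethers by SN2 attack at methyl in a basic medium in which benzylic cations cannot form, and returns to the route at 17. No new compound lies on its way.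

**Further compounds**

F1 | step 7 | (1R,2S)-2-{2,4-dihydroxy-6-[(E)-4-methoxy-2-(pivaloyloxy)styryl]phenyl}-2-(3,5-dimethoxyphenyl)-1-[4-(triflyloxy)phenyl]ethanol | FC(F)(F)S(=O)(=O)Oc1ccc(cc1)[C@H](O)[C@@H](c1cc(OC)cc(OC)c1)c1c(O)cc(O)cc1/C=C/c1ccc(OC)cc1OC(=O)C(C)(C)C
F2 | step 7 | (7aS,8aS) trans-dihydrobenzofuran stilbene: OH at C13b, (E)-4-methoxy-2-(pivaloyloxy)styryl at C9b, ring A as 4-triflate, ring B dimethoxy | FC(F)(F)S(=O)(=O)Oc1ccc([C@H]2Oc3cc(O)cc(/C=C/c4ccc(OC)cc4OC(=O)C(C)(C)C)c3[C@@H]2c2cc(OC)cc(OC)c2)cc1
F3 | step 10 | 11 carrying at C14b the chain (R)-CH(3,5-dimethoxyphenyl)–(S)-CH(OH)(4-triflyloxyphenyl) | FC(F)(F)S(=O)(=O)Oc1ccc(cc1)[C@H](O)[C@@H]1c2c(OCc3ccccc3)cc(OCc3ccccc3)c([C@@H](c3cc(OC)cc(OC)c3)[C@H](O)c3ccc(OS(=O)(=O)C(F)(F)F)cc3)c2C[C@@H](c2ccc(OC)cc2OC(=O)C(C)(C)C)c2c(OC)cc(OC)cc21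
F4 | step 10 | as F3, free phenols at C11b and C13b in place of the benzyl ethers | FC(F)(F)S(=O)(=O)Oc1ccc(cc1)[C@H](O)[C@@H]1c2c(O)cc(O)c([C@@H](c3cc(OC)cc(OC)c3)[C@H](O)c3ccc(OS(=O)(=O)C(F)(F)F)cc3)c2C[C@@H](c2ccc(OC)cc2OC(=O)C(C)(C)C)c2c(OC)cc(OC)cc21
F0 | step 13 | none | none
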